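**Plan**

1. Retrosynthetic cuts: the three C=CH2 groups (C7 methylidene, isopropenyl, acrylate) go back to a ketone, an amide and an aldehyde. C4–C5 is cut by a retro-oxy-Cope, which re-forms C2–C7 and shrinks the ten-membered ring to the six-membered ring of a bicyclo[4.2.0]octanone. C1–C12 is cut by a retro-Wolff step, then C2–C7 (allylation), C1–C2 (aldol) and C9–C10 (conjugate addition).
2. Enabling feature: the cyclobutane C1–C10–C11–C12 carries on C12 one carbon (C13, the isopropenyl carbon) next to the methyl-bearing quaternary C1. With C13 placed as a ring carbonyl between C1 and C12, the four-membered ring becomes the five-membered ring of a trans-fused 7a-methylhydrindan-1-one, so C1–C12 can be made by ring contraction that pushes C13 out of the ring.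
3. Forward order: cyclopentenone → three-component coupling → six-membered ring (C2–C7) → diazo ketone → four-membered ring (C1–C12) → ten-membered ring by anionic oxy-Cope (C4–C5 formed, C2–C7 broken) → reduction and three methylenations.
4. Stereochemistry: C10 from a Cu-catalysed asymmetric conjugate addition; C1 by trans enolate trapping; C2 (relay centre) from the chair allylation; C12 by protonation anti to the angular methyl; C4 by chair [3,3] chirality transfer from C2 through an (E)-alkene; C6 by peripheral protonation of the ring enolate.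

Key step: step 6

Remark: locants C1–C12 are the bicyclo[8.2.0]dodecane locants of the target (C1 methyl-bearing fusion carbon, C4 acrylate-bearing, C6 prenyl-bearing, C7 methylidene-bearing, C10 fusion CH, C12 isopropenyl-bearing; C13 is the carbon on C12) and are used for every intermediate. The phosphate-bearing carbon of 6–8 is assumed to be an epimer mixture, which is without consequence because it becomes part of an allyl system.

**Route**

Step 1
Reactants: 1 2-methylcyclopent-2-en-1-one; 2 2-(2-bromoethyl)-1,3-dioxolane; 3 acrolein
Product: 7 allylic diethyl phosphate of the trans-2,3-disubstituted 2-methylcyclopentanone, via Grignard reagent 4 (not isolated), via magnesium enolate 5 (not isolated), via magnesium aldolate 6 (not isolated)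
Conditions: 2, Mg, THF, 25 °C; then 1, Cu(OTf)2 (3 mol %), chiral NHC ligand (4 mol %), Et2O, −30 °C; then 3, −78 °C; then ClP(O)(OEt)2, −78 → 0 °C
Reagents that add atoms: diethyl chlorophosphate CCOP(=O)(Cl)OCC
Why: Copper-catalysed asymmetric conjugate addition of the Grignard reagent to the α-methyl enone with enolate trapping (a known reaction class for 2-methylcycloalkenones) sets C10, the ligand antipode being chosen for the configuration drawn; the magnesium enolate then adds 1,2 to acrolein on the face anti to the new C10 chain, which makes the quaternary C1 with the two chains trans, and O-phosphorylation blocks retro-aldol cleavage and supplies the allylic leaving group (three-component conjugate addition–aldol coupling).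

Step 2
Reactants: 7 allylic phosphate acetal
Product: 8 keto aldehyde phosphate
Conditions: PPTS (cat.), acetone/H2O (10:1), 50 °C
Reagents that add atoms: water O
Why: Acid-catalysed acetal hydrolysis frees the C7 aldehyde, while the allylic phosphate, the ketone and the non-enolisable quaternary centre should be stable to pyridinium tosylate.

Step 3
Reactants: 8 keto aldehyde phosphate
Product: 11 trans-hydrindanone alcohol with C2 vinyl, via allylic iodide 9 (not isolated), via allylchromium species 10 (not isolated)
Conditions: CrCl2 (4 equiv), LiI (0.2 equiv), THF/DMPU, 0 °C → rt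
Reagents that add atoms: none
Why: Intramolecular Nozaki–Hiyama allylation: iodide opens the allylic phosphate by SN2′, Cr(II) gives the (E)-γ-substituted allylchromium, and this adds through its γ-carbon (C2) in a chair Zimmerman–Traxler transition state fused to the forming chair cyclohexane (angular methyl axial because the five-membered ring is trans-fused), so the C2 vinyl and C7 hydroxyl should end trans-diequatorial with the vinyl cis to the methyl; attack through the α-terminus would need an eight-membered ring.

Step 4
Reactants: 11 trans-hydrindanone alcohol; 12 4,4-diethoxybut-1-ene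
Product: 13 (E)-4,4-diethoxybutenyl hydrindanone alcohol
Conditions: 12 (5 equiv), Hoveyda–Grubbs II catalyst (5 mol %), CH2Cl2, 40 °C
Reagents that add atoms: none
Why: Olefin cross-metathesis of the only alkene of 11 with an excess of the unhindered terminal partner should give the thermodynamically preferred (E)-1,2-disubstituted alkene, whose geometry is needed for the later chirality transfer; alcohol, ketone and acetal are tolerated by the ruthenium carbene.

Step 5
Reactants: 13 hydrindanone alcohol
Product: 15 2-diazo ketone, via bis-trifluoroacetyl compound 14 (not isolated)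
Conditions: LiHMDS (2.2 equiv), THF, −78 °C; CF3CO2CH2CF3 (2.4 equiv); then MsN3, Et3N, H2O, MeCN, rt; aq. NaHCO3
Reagents that add atoms: methanesulfonyl azide CS(=O)(=O)N=[N+]=[N-]
Why: Detrifluoroacetylative diazo transfer (Regitz-type) at the only enolisable α-carbon of the cyclopentanone (C12; C1 is quaternary); the hydroxyl is trifluoroacetylated in passing and freed again on bicarbonate work-up.

Step 6
Reactants: 15 2-diazo ketone
Product: 17 bicyclo[4.2.0]octane morpholine amide, via ketene 16 (not isolated)
Conditions: hν (365 nm), morpholine (5 equiv), THF, 0 °C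
Reagents that add atoms: morpholine C1COCCN1
Why: Irradiation of the cyclic α-diazo ketone, which is locked s-cis, expels N2 with concerted 1,2-shift of the C1–C13 bond to C12 (photochemical Wolff rearrangement); the quaternary C1 migrates with retention and the C1–C12 bond of the cyclobutane is formed, while C13 leaves the ring as a ketene carbon that morpholine captures as the amide. The closest known reaction type is the ring contraction of 2-diazocycloalkanones, in particular of trans-hydrindanone-type 16-diazo-17-oxo steroids to trans-fused D-nor cyclobutanes that carry the angular methyl. The four-membered ring is closed by contraction of the five-membered ring (a 1,2-shift), not by an end-to-end cyclisation, which is why the strained trans-fused bicyclo[4.2.0]octane is reachable from the unstrained trans-hydrindanone. The new stereocentre C12 is set when the amide enol is protonated on the face opposite the pseudo-axial angular methyl, which places the acyl group pseudo-equatorial, cis to the methyl and cis to C9; this should also be the more stable epimer. The selectivity needed is rearrangement over carbene-type O–H, N–H or C–H insertion and cyclopropanation; it is secured by the enforced s-cis geometry (concerted path without a free carbene), by the excess of morpholine, and by the C7 hydroxyl being unable to reach the ketene (C12 is anti to C7 about C1–C2).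

Step 7
Reactants: 17 hydroxy amide
Product: 18 C7 ketone
Conditions: Dess–Martin periodinane, NaHCO3, CH2Cl2, 0 °C → rt
Reagents that add atoms: none
Why: Dess–Martin oxidation under buffered, non-basic conditions should give the β,γ-unsaturated ketone without epimerising C2 or moving the double bond into conjugation; amide and acetal are inert.

Step 8
Reactants: 19 2,3-dibromoprop-1-ene; 20 (2-methylprop-1-en-1-yl)magnesium bromide
Product: 21 2-bromo-5-methylhexa-1,4-diene
Conditions: CuI (5 mol %), THF, 0 °C → rt
Reagents that add atoms: none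
Why: Copper-catalysed allylic substitution of the allylic bromide by the alkenyl Grignard reagent (SN2 and SN2′ lead to the same skipped diene) leaves the vinylic bromide for the later halogen–lithium exchange.

Step 9
Reactants: 18 C7 ketone; 21 2-bromo-5-methylhexa-1,4-diene
Product: 24 tertiary dialkenyl alcohol, via alkenyllithium 22 (not isolated), via organocerium reagent 23 (not isolated)
Conditions: 21, t-BuLi (2 equiv), Et2O, −78 °C; CeCl3, THF, −78 °C; then 18, −78 °C
Reagents that add atoms: none
Why: Bromine–lithium exchange and transmetalation give a weakly basic organocerium reagent that adds 1,2 to the enolisable ketone from the equatorial direction, anti to the 1,3-related axial angular methyl, so the C7 carbinol should have an axial hydroxyl and the two alkenyl groups trans-diequatorial; the tertiary amide does not react at −78 °C.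

Step 10
Reactants: 24 tertiary dialkenyl alcohol
Product: 27 (E)-cyclodecenone, via potassium alkoxide 25 (not isolated), via potassium enolate 26 (not isolated)
Conditions: KHMDS (1.1 equiv), 18-crown-6, THF, 0 °C → rt; then AcOH, −78 °C
Reagents that add atoms: none
Why: Anionic oxy-Cope rearrangement: the alkoxide-accelerated [3,3] shift through the chair transition state open to the trans-diequatorial dialkenyl alcohol breaks C2–C7 and forms C4–C5, gives the (E)-cyclodecenone enolate and transfers the C2 configuration through the (E)-alkene to the new stereocentre C4; kinetic C-protonation of the enolate on its peripheral face at −78 °C is then expected to set C6.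

Step 11
Reactants: 27 (E)-cyclodecenone
Product: 28 saturated ten-membered ketone
Conditions: 2-nitrobenzenesulfonohydrazide, Et3N, CH2Cl2, rt
Reagents that add atoms: none
Why: Diimide reduction (concerted syn hydrogen transfer from diimide released by the sulfonohydrazide) should remove the strained (E)-disubstituted ring alkene and leave the trisubstituted prenyl alkene; being metal-free and nearly neutral it should not epimerise C6.

Step 12
Reactants: 28 saturated ketone
Product: 29 C7-methylidene amide
Conditions: Zn, CH2Br2, TiCl4 (pre-formed Lombardo reagent), THF/CH2Cl2, 0 °C → rt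
Reagents that add atoms: dibromomethane BrCBr
Why: Lombardo methylenation converts the hindered α-branched ketone into the C7 methylidene group under non-basic conditions that keep the α-stereocentre C6, and does not touch the tertiary amide or the acetal.

Step 13
Reactants: 29 C7-methylidene amide
Product: 31 C12 methyl ketone, via lithium hemiaminal adduct 30 (not isolated)
Conditions: MeLi (3 equiv), THF, −78 → 0 °C; sat. aq. NH4Cl
Reagents that add atoms: methyllithium [Li]C
Why: Addition of methyllithium to the morpholine amide stops at the tetrahedral adduct, which gives the methyl ketone on work-up (ketone synthesis from a tertiary amide) and removes the morpholine helper; the acetyl group stays pseudo-equatorial, cis to the angular methyl.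

Step 14
Reactants: 31 C12 methyl ketone
Product: 32 isopropenyl diethyl acetal
Conditions: Ph3PCH3Br, KOt-Bu, THF, 0 °C → rt
Reagents that add atoms: methyltriphenylphosphonium bromide C[P+](c1ccccc1)(c1ccccc1)c1ccccc1.[Br-]
Why: Wittig methylenation of the only carbonyl group gives the isopropenyl group; any enolisation by the ylide can only return the preferred C12 epimer.

Step 15
Reactants: 32 isopropenyl diethyl acetal
Product: 33 C4 acetaldehyde
Conditions: PPTS (cat.), acetone/H2O, 40 °C
Reagents that add atoms: water O
Why: Mild acid-catalysed acetal hydrolysis liberates the aldehyde without isomerising the 1,1-disubstituted or trisubstituted alkenes.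

Step 16
Reactants: 33 C4 acetaldehyde
Product: 34 2-substituted acrolein
Conditions: 37 % aq. CH2O, pyrrolidine (10 mol %), EtCO2H (10 mol %), i-PrOH, 45 °C
Reagents that add atoms: formaldehyde C=O
Why: Amine/acid-catalysed α-methylenation of the aldehyde with formaldehyde (Mannich condensation and elimination) gives the α-methylene aldehyde; C4 is β to the carbonyl and is not epimerised.

Step 17
Reactants: 34 2-substituted acrolein
Product: 36 target CNP0314186.1, via acrylic acid 35 (not isolated)
Conditions: NaClO2, NaH2PO4, 2-methyl-2-butene (large excess), t-BuOH/H2O, 0 °C; then TMSCHN2, MeOH/toluene, 0 °C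
Reagents that add atoms: sodium chlorite [Na+].[O-]Cl=O; trimethylsilyldiazomethane C[Si](C)(C)C=[N+]=[N-]
Why: Pinnick oxidation of the enal, with a large excess of 2-methyl-2-butene to consume hypochlorous acid before it reaches the other alkenes, and O-methylation of the acid with trimethylsilyldiazomethane give the methyl acrylate of the target.

**Compound list**

1 | 2-methylcyclopent-2-en-1-one | CC1=CCCC1=O | starting material
2 | 2-(2-bromoethyl)-1,3-dioxolane | BrCCC1OCCO1 | starting material
3 | acrolein (prop-2-enal) | C=CC=O | starting material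
4 | [2-(1,3-dioxolan-2-yl)ethyl]magnesium bromide (not isolated) | Br[Mg]CCC1OCCO1 | intermediate
5 | bromomagnesium enolate of 3-[2-(1,3-dioxolan-2-yl)ethyl]-2-methylcyclopentanone, C10 as in the target (not isolated) | C1(CC[C@@H]2CCC(O[Mg]Br)=C2C)OCCO1 | intermediate
6 | bromomagnesium aldolate from 5 and acrolein, C1 chain trans to the C10 chain (not isolated) | C1(CC[C@@H]2CCC(=O)[C@@]2(C)C(O[Mg]Br)C=C)OCCO1 | intermediate
7 | diethyl 1-{2-[2-(1,3-dioxolan-2-yl)ethyl]-1-methyl-5-oxocyclopentyl}prop-2-en-1-yl phosphate; propenyl chain trans to the acetal chain, methyl cis to it; both epimers at the phosphate carbon | C1(CC[C@@H]2CCC(=O)[C@@]2(C)C(OP(=O)(OCC)OCC)C=C)OCCO1 | intermediate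
8 | diethyl 1-[1-methyl-5-oxo-2-(3-oxopropyl)cyclopentyl]prop-2-en-1-yl phosphate; ring stereochemistry as 7 | O=CCC[C@@H]1CCC(=O)[C@@]1(C)C(OP(=O)(OCC)OCC)C=C | intermediate
9 | 3-{2-[(E)-3-iodoprop-1-enyl]-2-methyl-3-oxocyclopentyl}propanal (not isolated) | O=CCC[C@@H]1CCC(=O)[C@@]1(C)/C=C/CI | intermediate
10 | (E)-allylchromium(III) dichloride derived from 9 (not isolated) | O=CCC[C@@H]1CCC(=O)[C@@]1(C)/C=C/C[Cr](Cl)Cl | intermediate
11 | 6-hydroxy-7a-methyl-7-vinyloctahydro-1H-inden-1-one; trans ring fusion, 6-OH and 7-vinyl both equatorial (trans), vinyl cis to the angular methyl | O[C@H]1CC[C@@H]2CCC(=O)[C@@]2(C)[C@@H]1C=C | intermediate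
12 | 4,4-diethoxybut-1-ene | C=CCC(OCC)OCC | starting material
13 | 7-[(E)-4,4-diethoxybut-1-enyl]-6-hydroxy-7a-methyloctahydro-1H-inden-1-one; stereochemistry as 11 | O[C@H]1CC[C@@H]2CCC(=O)[C@@]2(C)[C@@H]1/C=C/CC(OCC)OCC | intermediate
14 | 2-(trifluoroacetyl) derivative of 13 with the 6-hydroxyl as trifluoroacetate (not isolated) | FC(F)(F)C(=O)O[C@H]1CC[C@@H]2CC(C(=O)C(F)(F)F)C(=O)[C@@]2(C)[C@@H]1/C=C/CC(OCC)OCC | intermediate
15 | 2-diazo-7-[(E)-4,4-diethoxybut-1-enyl]-6-hydroxy-7a-methyloctahydro-1H-inden-1-one | O[C@H]1CC[C@@H]2CC(=[N+]=[N-])C(=O)[C@@]2(C)[C@@H]1/C=C/CC(OCC)OCC | intermediate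
16 | 8-(oxomethylidene)bicyclo[4.2.0]octane ketene formed from 15 (not isolated) | O[C@H]1CC[C@@H]2CC(=C=O)[C@@]2(C)[C@@H]1/C=C/CC(OCC)OCC | intermediate
17 | {2-[(E)-4,4-diethoxybut-1-enyl]-3-hydroxy-1-methylbicyclo[4.2.0]octan-8-yl}(morpholin-4-yl)methanone; trans ring fusion, acyl group cis to the angular methyl | O[C@H]1CC[C@@H]2C[C@H](C(=O)N3CCOCC3)[C@@]2(C)[C@@H]1/C=C/CC(OCC)OCC | intermediate
18 | 2-[(E)-4,4-diethoxybut-1-enyl]-1-methyl-8-(morpholine-4-carbonyl)bicyclo[4.2.0]octan-3-one; stereochemistry as 17 | O=C1CC[C@@H]2C[C@H](C(=O)N3CCOCC3)[C@@]2(C)[C@@H]1/C=C/CC(OCC)OCC | intermediate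
19 | 2,3-dibromoprop-1-ene | C=C(Br)CBr | starting material
20 | (2-methylprop-1-en-1-yl)magnesium bromide | CC(C)=C[Mg]Br | starting material
21 | 2-bromo-5-methylhexa-1,4-diene | C=C(Br)CC=C(C)C | intermediate
22 | (5-methylhexa-1,4-dien-2-yl)lithium (not isolated) | [Li]C(=C)CC=C(C)C | intermediate
23 | dichloro(5-methylhexa-1,4-dien-2-yl)cerium (not isolated) | Cl[Ce](Cl)C(=C)CC=C(C)C | intermediate
24 | 3-hydroxy-3-(5-methylhexa-1,4-dien-2-yl) derivative of 18; hydroxyl axial and cis to the angular methyl, the two alkenyl groups trans-diequatorial | C=C(CC=C(C)C)[C@@]1(O)CC[C@@H]2C[C@H](C(=O)N3CCOCC3)[C@@]2(C)[C@@H]1/C=C/CC(OCC)OCC | intermediate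
25 | potassium alkoxide of 24 (not isolated) | C=C(CC=C(C)C)[C@@]1(O[K])CC[C@@H]2C[C@H](C(=O)N3CCOCC3)[C@@]2(C)[C@@H]1/C=C/CC(OCC)OCC | intermediate
26 | potassium C6=C7 enolate of ketone 27 (not isolated) | [K]OC=1CC[C@@H]2C[C@H](C(=O)N3CCOCC3)[C@@]2(C)/C=C/[C@H](CC(OCC)OCC)CC=1CC=C(C)C | intermediate
27 | [(2E)-4-(2,2-diethoxyethyl)-1-methyl-6-(3-methylbut-2-enyl)-7-oxobicyclo[8.2.0]dodec-2-en-12-yl](morpholin-4-yl)methanone; C1, C4, C6, C10, C12 as in the target | O=C1CC[C@@H]2C[C@H](C(=O)N3CCOCC3)[C@@]2(C)/C=C/[C@H](CC(OCC)OCC)C[C@H]1CC=C(C)C | intermediate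
28 | 2,3-dihydro derivative of 27 (saturated ten-membered ketone) | O=C1CC[C@@H]2C[C@H](C(=O)N3CCOCC3)[C@@]2(C)CC[C@H](CC(OCC)OCC)C[C@H]1CC=C(C)C | intermediate
29 | [4-(2,2-diethoxyethyl)-1-methyl-7-methylidene-6-(3-methylbut-2-enyl)bicyclo[8.2.0]dodecan-12-yl](morpholin-4-yl)methanone | C=C1CC[C@@H]2C[C@H](C(=O)N3CCOCC3)[C@@]2(C)CC[C@H](CC(OCC)OCC)C[C@H]1CC=C(C)C | intermediate
30 | lithium alkoxide adduct of methyllithium to the amide of 29 (not isolated) | C=C1CC[C@@H]2C[C@H](C(C)(O[Li])N3CCOCC3)[C@@]2(C)CC[C@H](CC(OCC)OCC)C[C@H]1CC=C(C)C | intermediate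
31 | 1-[4-(2,2-diethoxyethyl)-1-methyl-7-methylidene-6-(3-methylbut-2-enyl)bicyclo[8.2.0]dodecan-12-yl]ethanone | C=C1CC[C@@H]2C[C@H](C(C)=O)[C@@]2(C)CC[C@H](CC(OCC)OCC)C[C@H]1CC=C(C)C | intermediate
32 | 4-(2,2-diethoxyethyl)-1-methyl-7-methylidene-6-(3-methylbut-2-enyl)-12-(prop-1-en-2-yl)bicyclo[8.2.0]dodecane | C=C1CC[C@@H]2C[C@H](C(=C)C)[C@@]2(C)CC[C@H](CC(OCC)OCC)C[C@H]1CC=C(C)C | intermediate
33 | 2-[1-methyl-7-methylidene-6-(3-methylbut-2-enyl)-12-(prop-1-en-2-yl)bicyclo[8.2.0]dodecan-4-yl]acetaldehyde | C=C1CC[C@@H]2C[C@H](C(=C)C)[C@@]2(C)CC[C@H](CC=O)C[C@H]1CC=C(C)C | intermediate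
34 | 2-[1-methyl-7-methylidene-6-(3-methylbut-2-enyl)-12-(prop-1-en-2-yl)bicyclo[8.2.0]dodecan-4-yl]prop-2-enal | C=C1CC[C@@H]2C[C@H](C(=C)C)[C@@]2(C)CC[C@H](C(=C)C=O)C[C@H]1CC=C(C)C | intermediate
35 | the corresponding prop-2-enoic acid (not isolated) | C=C1CC[C@@H]2C[C@H](C(=C)C)[C@@]2(C)CC[C@H](C(=C)C(=O)O)C[C@H]1CC=C(C)C | intermediate
36 | methyl 2-[(1S,4S,6R,10R,12R)-1-methyl-7-methylidene-6-(3-methylbut-2-enyl)-12-(prop-1-en-2-yl)bicyclo[8.2.0]dodecan-4-yl]prop-2-enoate (CNP0314186.1) | C=C1CC[C@@H]2C[C@H](C(=C)C)[C@@]2(C)CC[C@H](C(=C)C(=O)OC)C[C@H]1CC=C(C)C | target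

**Totals and risks**

Total step count: 17. Longest linear sequence: 16 (steps 1–7 and 9–17; step 8 is a one-step branch).

Steps most likely to fail:

Step 1. What may go wrong: insufficient enantioinduction in the copper-catalysed addition to the α-substituted enone, and slow or reversible aldol trapping of the hindered magnesium enolate. Fallback, setting out from 4 and returning at 7: the three events are separated. Copper-catalysed asymmetric 1,4-addition of 4 to commercial cyclopent-2-en-1-one (the standard substrate for this catalysis) gives magnesium enolate F1, which is methylated with iodomethane in the presence of DMPU to the trans-2-methyl ketone F2. Thermodynamic silylation (Me3SiCl, Et3N, DMF, 80 °C) gives the tetrasubstituted silyl enol ether F3. Methyllithium (THF, 0 °C) liberates lithium enolate F4, which adds to acrolein at −78 °C to give lithium aldolate F5; phosphorylation with diethyl chlorophosphate then gives 7.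

Step 10. What may go wrong: protonation of the medium-ring enolate on the face other than the planned one, equilibration at C6 during work-up, or fragmentation of the hindered alkoxide instead of the [3,3] shift.

Step 6. What may go wrong: diversion of the excited diazo ketone into insertion or addition reactions with the free hydroxyl, morpholine or the alkene, and a reluctant 1,2-shift because the product is a strained trans-fused cyclobutane. Fallback, setting out from 7 and returning at 17: the ring contraction is moved in front of the six-membered ring closure, so it runs on a monocyclic, hydroxyl-free ketone. Diazo transfer as in step 5 gives diazo ketone F6. Irradiation with morpholine gives ketene F7 and then the monocyclic cyclobutane amide F8. Acetal hydrolysis gives aldehyde F9. CrCl2/LiI closes the six-membered ring by way of allylic iodide F10 and allylchromium species F11 to the vinyl bicyclo[4.2.0]octanol F12, and cross-metathesis with 12 gives 17.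

Further compounds
F1 | step 1 | bromomagnesium enolate of 3-[2-(1,3-dioxolan-2-yl)ethyl]cyclopentanone | C1(CC[C@@H]2CCC(O[Mg]Br)=C2)OCCO1
F2 | step 1 | trans-3-[2-(1,3-dioxolan-2-yl)ethyl]-2-methylcyclopentanone | C1(CC[C@@H]2CCC(=O)[C@H]2C)OCCO1
F3 | step 1 | 1-(trimethylsilyloxy)-2-methyl-3-[2-(1,3-dioxolan-2-yl)ethyl]cyclopent-1-ene | C1(CC[C@@H]2CCC(O[Si](C)(C)C)=C2C)OCCO1
F4 | step 1 | lithium enolate corresponding to 5 | C1(CC[C@@H]2CCC(O[Li])=C2C)OCCO1
F5 | step 1 | lithium aldolate corresponding to 6 | C1(CC[C@@H]2CCC(=O)[C@@]2(C)C(O[Li])C=C)OCCO1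
F6 | step 6 | 4-diazo derivative of 7 (diazo group on C12) | C1(CC[C@@H]2CC(=[N+]=[N-])C(=O)[C@@]2(C)C(OP(=O)(OCC)OCC)C=C)OCCO1
F7 | step 6 | monocyclic cyclobutylidene ketene from F6 | C1(CC[C@@H]2CC(=C=O)[C@@]2(C)C(OP(=O)(OCC)OCC)C=C)OCCO1
F8 | step 6 | monocyclic cyclobutane morpholine amide with dioxolane and allylic phosphate | C1(CC[C@@H]2C[C@H](C(=O)N3CCOCC3)[C@@]2(C)C(OP(=O)(OCC)OCC)C=C)OCCO1
F9 | step 6 | aldehyde from F8 | O=CCC[C@@H]1C[C@H](C(=O)N2CCOCC2)[C@@]1(C)C(OP(=O)(OCC)OCC)C=C
F10 | step 6 | (E)-allylic iodide from F9 | O=CCC[C@@H]1C[C@H](C(=O)N2CCOCC2)[C@@]1(C)/C=C/CI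
F11 | step 6 | (E)-allylchromium(III) dichloride from F10 | O=CCC[C@@H]1C[C@H](C(=O)N2CCOCC2)[C@@]1(C)/C=C/C[Cr](Cl)Cl
F12 | step 6 | (3-hydroxy-1-methyl-2-vinylbicyclo[4.2.0]octan-8-yl)(morpholin-4-yl)methanone, stereochemistry as 17 | O[C@H]1CC[C@@H]2C[C@H](C(=O)N3CCOCC3)[C@@]2(C)[C@@H]1C=C
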